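**Retrosynthetic overview**

1. Target ⇐ thiolate O-demethylation and twofold ortho-lithiation/formylation of a trimethoxyphenyl eudesmane-4α,11-diol ⇐ Markovnikov hydration of a C4=CH2 alkene ⇐ Wittig methylenation of a trans-fused decalin-4-one.
2. Ring B (C5–C6–C7–C8–C9–C10) is closed last: the decalinone ⇐ α-face hydrogenation of a 5,7-dien-4-one ⇐ thermal 6π-electrocyclisation (C9–C10 bond) of the 2-acyl-hexatriene C10=C5(C4=O)–C6=C7(C11)–C8=C9, assembled on ring A by Sonogashira coupling, trans-hydrostannation and Stille vinylation.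
3. Enabling feature: ring B carries only the C7 carbinol side chain, its fusion atom C10 is quaternary (CH3, C1, C5, C9), and C5 bears the oxygenated C4. Ring B is therefore the cyclohexadiene of a triene whose terminus C10 is a ring-A alkene carbon, whose position 2 (C5) holds the C4 carbonyl (the later C4 carbinol), and whose closure is steered by the C1 stereocentre.
4. Ring A (2-iodo-3-methyl-4-substituted cyclohexenone) ⇐ methyl cuprate addition/dehydrogenation and α-iodination of a 4-substituted cyclohexenone ⇐ enamine-catalysed Michael addition to methyl vinyl ketone and aldol condensation of (S)-3-aryl-5-methylhexanal; C1' ⇐ iminium-catalysed Friedel–Crafts addition of 1,3,5-trimethoxybenzene to (E)-5-methylhex-2-enal.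
5. Order of rings: arene (purchased) → ring A (step 4) → ring B (step 9).

Key step: step 9

Remark: positions are named by eudesmane numbering throughout, also in monocyclic intermediates (C1 carries the benzylic carbon C1'; C4 the ring carbinol and methyl; C5/C10 the ring fusion, C10 with methyl; C7 the carbinol carbon C11; β = same side as the C10 methyl group). It is assumed that both amine catalysts induce in the sense of the accepted iminium and enamine shielding models and that all numbered starting materials are catalogue chemicals.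

Step 1
Reactants: 1 isovaleraldehyde (3-methylbutanal); 2 (triphenylphosphoranylidene)acetaldehyde
Product: 3 (E)-5-methylhex-2-enal
Conditions: toluene, 80 °C
Reagents that add atoms: none
Why: Wittig olefination with a formyl-stabilised ylide, which should give the E-enal; no stereocentre is formed.

Step 2
Reactants: 3 (E)-5-methylhex-2-enal; 4 1,3,5-trimethoxybenzene
Product: 5 (3S)-5-methyl-3-(2,4,6-trimethoxyphenyl)hexanal
Conditions: (2R,5R)-5-benzyl-2-tert-butyl-3-methylimidazolidin-4-one·CF3CO2H (20 mol %), CHCl3, −20 °C, 4 in threefold excess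
Reagents that add atoms: none
Why: Iminium-ion-catalysed Friedel–Crafts-type conjugate addition, in which the arene (about as nucleophilic as the 2-alkylfurans used in this reaction type) attacks the β-carbon of the E-iminium ion on the face left open by the benzyl group, so that the (2R,5R)-catalyst should set C1' as S (mirror image of the R-configured 3-arylbutanals given by the (2S,5S)-catalyst), while the excess of 4 suppresses a second alkylation.

Step 3
Reactants: 5 (3S)-5-methyl-3-(2,4,6-trimethoxyphenyl)hexanal; 6 methyl vinyl ketone (but-3-en-2-one)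
Product: 7 (2S,3S)-5-methyl-2-(3-oxobutyl)-3-(2,4,6-trimethoxyphenyl)hexanal
Conditions: (S)-2-[diphenyl(trimethylsilyloxy)methyl]pyrrolidine (10 mol %), ethyl 3,4-dihydroxybenzoate (20 mol %), neat, 4 °C
Reagents that add atoms: none
Why: Enamine-catalysed Michael addition of an aldehyde to an enone, in which the E-enamine reacts on the face opposite to the diphenyl(silyloxy)methyl group, so that the (S)-catalyst should set the future C1 as S under catalyst control.

Step 4
Reactants: 7 (2S,3S)-5-methyl-2-(3-oxobutyl)-3-(2,4,6-trimethoxyphenyl)hexanal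
Product: 8 (4R)-4-[(1S)-3-methyl-1-(2,4,6-trimethoxyphenyl)butyl]cyclohex-2-en-1-one
Conditions: LiOH (10 mol %), i-PrOH, rt
Reagents that add atoms: none
Why: Intramolecular aldol condensation (methyl ketone enolate onto the aldehyde, then E1cB dehydration) closes ring A, and the mild base should leave the γ-stereocentre C1 untouched (its descriptor changes only through the priority rules).

Step 5
Reactants: 8 (4R)-4-[(1S)-3-methyl-1-(2,4,6-trimethoxyphenyl)butyl]cyclohex-2-en-1-one
Product: 10 (4S)-3-methyl-4-[(1S)-3-methyl-1-(2,4,6-trimethoxyphenyl)butyl]cyclohex-2-en-1-one, via lithium enolate 9 (not isolated)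
Conditions: Me2CuLi (from MeLi, CuI), Et2O, −78 °C; then PhS(Cl)=N-t-Bu, THF, −78 °C to rt
Reagents that add atoms: lithium dimethylcuprate, [Li+].C[Cu-]C
Why: Cuprate conjugate addition (anti to the C1 substituent) gives enolate 9 regiospecifically, and Mukaiyama dehydrogenation with N-tert-butylbenzenesulfinimidoyl chloride (sulfur attack at C5, syn-elimination of the C10 hydrogen) restores the C5=C10 enone, so the transient C10 centre is erased.

Step 6
Reactants: 10 (4S)-3-methyl-4-[(1S)-3-methyl-1-(2,4,6-trimethoxyphenyl)butyl]cyclohex-2-en-1-one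
Product: 11 (4S)-2-iodo-3-methyl-4-[(1S)-3-methyl-1-(2,4,6-trimethoxyphenyl)butyl]cyclohex-2-en-1-one
Conditions: I2, pyridine, DMAP (cat.), CH2Cl2, rt
Reagents that add atoms: iodine, I-I
Why: Johnson α-iodination of an enone (conjugate addition of the amine at C10, iodination of the enolate at C5, elimination), which should spare the trimethoxyphenyl ring because molecular iodine without an oxidant is too weak an electrophile for it.

Step 7
Reactants: 11 (4S)-2-iodo-3-methyl-4-[(1S)-3-methyl-1-(2,4,6-trimethoxyphenyl)butyl]cyclohex-2-en-1-one; 12 2-methylbut-3-yn-2-ol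
Product: 13 (4S)-2-(3-hydroxy-3-methylbut-1-yn-1-yl)-3-methyl-4-[(1S)-3-methyl-1-(2,4,6-trimethoxyphenyl)butyl]cyclohex-2-en-1-one
Conditions: PdCl2(PPh3)2 (5 mol %), CuI (10 mol %), i-Pr2NH, THF, rt
Reagents that add atoms: none
Why: Sonogashira coupling of an α-iodoenone, a substrate class that undergoes oxidative addition readily, brings in C6, C7 and the C11 carbinol without touching C1.

Step 8
Reactants: 13 (4S)-2-(3-hydroxy-3-methylbut-1-yn-1-yl)-3-methyl-4-[(1S)-3-methyl-1-(2,4,6-trimethoxyphenyl)butyl]cyclohex-2-en-1-one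
Product: 14 (4S)-2-[(1Z)-3-hydroxy-3-methyl-2-(tributylstannyl)but-1-en-1-yl]-3-methyl-4-[(1S)-3-methyl-1-(2,4,6-trimethoxyphenyl)butyl]cyclohex-2-en-1-one
Conditions: Bu3SnH, [Cp*RuCl]4 (2.5 mol %), CH2Cl2, rt
Reagents that add atoms: tributyltin hydride, CCCC[SnH](CCCC)CCCC
Why: Ruthenium-catalysed trans-hydrostannation of a propargylic alcohol, in which the free hydroxyl group steers tin to the proximal alkyne carbon C7 and H and Sn add anti, so that ring carbon C5 and tin end up cis on the new C6=C7 bond.

Step 9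
Reactants: 14 (4S)-2-[(1Z)-3-hydroxy-3-methyl-2-(tributylstannyl)but-1-en-1-yl]-3-methyl-4-[(1S)-3-methyl-1-(2,4,6-trimethoxyphenyl)butyl]cyclohex-2-en-1-one; 15 vinyl bromide (bromoethene)
Product: 17 11-hydroxy-1β-[(1S)-3-methyl-1-(2,4,6-trimethoxyphenyl)butyl]-15-nor-eudesma-5,7-dien-4-one (10β-methyl), via triene 16 (not isolated)
Conditions: Pd(PPh3)4 (5 mol %), CuI (10 mol %), CsF, DMF, 40 °C; then 80 °C
Reagents that add atoms: none
Why: The Stille coupling (retention at C7) should give triene 16, in which C5 and the vinyl group are cis on C6=C7, and 16 should close thermally by a disrotatory 6π-electrocyclisation that forms the C9–C10 bond and thereby the six-membered ring B, whose six atoms are the six triene carbons. The closest known reactions are the thermal ring closures of 2-acyl-hexatrienes, where a carbonyl group on triene position 2 (here C4=O on C5) lowers the barrier markedly, and the thermal closure of previtamin D to the pyrocalciferols, where a methyl-bearing ring carbon becomes quaternary in the same way. C10 is the only new stereocentre (C9 is a CH2 group): allylic strain against the C10 methyl group holds the C1 side chain pseudoaxial on ring A, so C9 should bond to the opposite face and leave the C10 methyl group cis to the side chain, as in the target. The selectivity needed is ring closure ahead of 1,7-hydrogen shifts from the C10 methyl group or C1–H to C9; these shifts are reversible, whereas closure is irreversible and ends in a dienone conjugated from C4=O to C8. The alkene geometry required for closure is secured by the trans-hydrostannation of step 8, and the carbinol group, being trans to C5, cannot add to the enone.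

Step 10
Reactants: 17 11-hydroxy-1β-[(1S)-3-methyl-1-(2,4,6-trimethoxyphenyl)butyl]-15-nor-eudesma-5,7-dien-4-one
Product: 18 11-hydroxy-1β-[(1S)-3-methyl-1-(2,4,6-trimethoxyphenyl)butyl]-15-nor-5α-eudesman-4-one (trans-fused, 7β-(2-hydroxyprop-2-yl), 10β-methyl)
Conditions: H2 (1 atm), 10% Pd/C, EtOAc, Et3N (trace), rt
Reagents that add atoms: none
Why: Heterogeneous hydrogenation of both ring-B alkenes from the α-face, opposite to the axial C10 methyl group and the C1 side chain, should set C5 (α-H, trans ring fusion, also the stable epimer next to the ketone) and C7 (α-H, equatorial β side chain).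

Step 11
Reactants: 18 11-hydroxy-1β-[(1S)-3-methyl-1-(2,4,6-trimethoxyphenyl)butyl]-15-nor-5α-eudesman-4-one
Product: 19 1β-[(1S)-3-methyl-1-(2,4,6-trimethoxyphenyl)butyl]-5α-eudesm-4(15)-en-11-ol
Conditions: Ph3PCH3Br, KOt-Bu, toluene, 80 °C
Reagents that add atoms: methylenetriphenylphosphorane, C=P(c1ccccc1)(c1ccccc1)c1ccccc1
Why: Wittig methylenation, a reaction type well established for hindered 4-oxodecalins, with excess ylide to carry the tertiary alcohol as its alkoxide; the all-equatorial trans-fused ketone should not epimerise at C5.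

Step 12
Reactants: 19 1β-[(1S)-3-methyl-1-(2,4,6-trimethoxyphenyl)butyl]-5α-eudesm-4(15)-en-11-ol
Product: 20 1β-[(1S)-3-methyl-1-(2,4,6-trimethoxyphenyl)butyl]-5α-eudesmane-4α,11-diol (4β-methyl)
Conditions: Mn(dpm)3 (10 mol %), PhSiH3, O2 (1 atm), i-PrOH/CH2Cl2, 0 °C
Reagents that add atoms: dioxygen, O=O
Why: Mukaiyama-type Markovnikov hydration by metal-hydride hydrogen atom transfer, in which the tertiary C4 radical should be trapped by O2 on the equatorial α-face because the axial β-approach is blocked by the syn-axial C10 methyl group, giving the 4α-OH/4β-CH3 carbinol.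

Step 13
Reactants: 20 1β-[(1S)-3-methyl-1-(2,4,6-trimethoxyphenyl)butyl]-5α-eudesmane-4α,11-diol
Product: 22 1β-[(1S)-1-(3,5-diformyl-2,4,6-trimethoxyphenyl)-3-methylbutyl]-5α-eudesmane-4α,11-diol, via lithium amino alkoxide 21 (not isolated)
Conditions: n-BuLi, TMEDA, THF, 0 °C; DMF, −78 to 0 °C; n-BuLi, 0 °C; DMF; aq. NH4Cl
Reagents that add atoms: N,N-dimethylformamide, CN(C)C=O
Why: Directed ortho-metalation between two methoxy groups followed by formylation, in which the lithium α-(dimethylamino)alkoxide 21 protects the first formyl group in the flask so that the second ring position can be lithiated and formylated in the same operation (the tertiary alcohols are carried as lithium alkoxides).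

Step 14
Reactants: 22 1β-[(1S)-1-(3,5-diformyl-2,4,6-trimethoxyphenyl)-3-methylbutyl]-5α-eudesmane-4α,11-diol
Product: 23 target
Conditions: NaSEt, DMF, 120 °C; then 1 M HCl
Reagents that add atoms: none
Why: Nucleophilic O-demethylation by thiolate (SN2 at methyl), made easy because every methoxy group is ortho or para to a formyl group that stabilises the departing phenoxide; tertiary alcohols, aldehydes and all stereocentres should be inert to these basic conditions.

**Compound list**

1 | isovaleraldehyde (3-methylbutanal) | CC(C)CC=O | starting material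
2 | (triphenylphosphoranylidene)acetaldehyde | O=CC=P(c1ccccc1)(c1ccccc1)c1ccccc1 | starting material
3 | (E)-5-methylhex-2-enal | CC(C)C/C=C/C=O | intermediate
4 | 1,3,5-trimethoxybenzene | COc1cc(OC)cc(OC)c1 | starting material
5 | (3S)-5-methyl-3-(2,4,6-trimethoxyphenyl)hexanal | CC(C)C[C@H](c1c(OC)cc(OC)cc1OC)CC=O | intermediate
6 | methyl vinyl ketone (but-3-en-2-one) | CC(=O)C=C | starting material
7 | (2S,3S)-5-methyl-2-(3-oxobutyl)-3-(2,4,6-trimethoxyphenyl)hexanal | CC(C)C[C@H](c1c(OC)cc(OC)cc1OC)[C@@H](C=O)CCC(C)=O | intermediate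
8 | (4R)-4-[(1S)-3-methyl-1-(2,4,6-trimethoxyphenyl)butyl]cyclohex-2-en-1-one | CC(C)C[C@H](c1c(OC)cc(OC)cc1OC)[C@@H]1CCC(=O)C=C1 | intermediate
9 | lithium enolate of 3,4-trans-3-methyl-4-[(1S)-3-methyl-1-(2,4,6-trimethoxyphenyl)butyl]cyclohexanone (enolate towards C2 of the ring) | CC(C)C[C@H](c1c(OC)cc(OC)cc1OC)[C@@H]1CCC(O[Li])=C[C@H]1C | intermediate
10 | (4S)-3-methyl-4-[(1S)-3-methyl-1-(2,4,6-trimethoxyphenyl)butyl]cyclohex-2-en-1-one | CC(C)C[C@H](c1c(OC)cc(OC)cc1OC)[C@@H]1CCC(=O)C=C1C | intermediate
11 | (4S)-2-iodo-3-methyl-4-[(1S)-3-methyl-1-(2,4,6-trimethoxyphenyl)butyl]cyclohex-2-en-1-one | CC(C)C[C@H](c1c(OC)cc(OC)cc1OC)[C@@H]1CCC(=O)C(I)=C1C | intermediate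
12 | 2-methylbut-3-yn-2-ol | CC(C)(O)C#C | starting material
13 | (4S)-2-(3-hydroxy-3-methylbut-1-yn-1-yl)-3-methyl-4-[(1S)-3-methyl-1-(2,4,6-trimethoxyphenyl)butyl]cyclohex-2-en-1-one | CC(C)C[C@H](c1c(OC)cc(OC)cc1OC)[C@@H]1CCC(=O)C(C#CC(C)(C)O)=C1C | intermediate
14 | (4S)-2-[(1Z)-3-hydroxy-3-methyl-2-(tributylstannyl)but-1-en-1-yl]-3-methyl-4-[(1S)-3-methyl-1-(2,4,6-trimethoxyphenyl)butyl]cyclohex-2-en-1-one | CC(C)C[C@H](c1c(OC)cc(OC)cc1OC)[C@@H]1CCC(=O)C(/C=C(\[Sn](CCCC)(CCCC)CCCC)C(C)(C)O)=C1C | intermediate
15 | vinyl bromide (bromoethene) | C=CBr | starting material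
16 | (4S)-2-[(1E)-2-(2-hydroxypropan-2-yl)buta-1,3-dien-1-yl]-3-methyl-4-[(1S)-3-methyl-1-(2,4,6-trimethoxyphenyl)butyl]cyclohex-2-en-1-one (ring carbon cis to the vinyl group) | CC(C)C[C@H](c1c(OC)cc(OC)cc1OC)[C@@H]1CCC(=O)C(/C=C(\C=C)C(C)(C)O)=C1C | intermediate
17 | 11-hydroxy-1β-[(1S)-3-methyl-1-(2,4,6-trimethoxyphenyl)butyl]-15-nor-eudesma-5,7-dien-4-one (10β-methyl) | CC(C)C[C@H](c1c(OC)cc(OC)cc1OC)[C@@H]1CCC(=O)C2=CC(C(C)(C)O)=CC[C@]21C | intermediate
18 | 11-hydroxy-1β-[(1S)-3-methyl-1-(2,4,6-trimethoxyphenyl)butyl]-15-nor-5α-eudesman-4-one (trans-fused, 7β side chain, 10β-methyl) | CC(C)C[C@H](c1c(OC)cc(OC)cc1OC)[C@@H]1CCC(=O)[C@@H]2C[C@H](C(C)(C)O)CC[C@]21C | intermediate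
19 | 1β-[(1S)-3-methyl-1-(2,4,6-trimethoxyphenyl)butyl]-5α-eudesm-4(15)-en-11-ol | CC(C)C[C@H](c1c(OC)cc(OC)cc1OC)[C@@H]1CCC(=C)[C@@H]2C[C@H](C(C)(C)O)CC[C@]21C | intermediate
20 | 1β-[(1S)-3-methyl-1-(2,4,6-trimethoxyphenyl)butyl]-5α-eudesmane-4α,11-diol (4β-methyl) | CC(C)C[C@H](c1c(OC)cc(OC)cc1OC)[C@@H]1CC[C@@](C)(O)[C@@H]2C[C@H](C(C)(C)O)CC[C@]21C | intermediate
21 | trilithium salt of the mono-formylation adduct of 20 (aryl C3 carries CH(OLi)NMe2; C4 and C11 alkoxides) | CC(C)C[C@H](c1c(OC)c(C(O[Li])N(C)C)c(OC)cc1OC)[C@@H]1CC[C@@](C)(O[Li])[C@@H]2C[C@H](C(C)(C)O[Li])CC[C@]21C | intermediate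
22 | 1β-[(1S)-1-(3,5-diformyl-2,4,6-trimethoxyphenyl)-3-methylbutyl]-5α-eudesmane-4α,11-diol | CC(C)C[C@H](c1c(OC)c(C=O)c(OC)c(C=O)c1OC)[C@@H]1CC[C@@](C)(O)[C@@H]2C[C@H](C(C)(C)O)CC[C@]21C | intermediate
23 | target | CC(C)C[C@H](c1c(O)c(C=O)c(O)c(C=O)c1O)[C@@H]1CC[C@@](C)(O)[C@@H]2C[C@H](C(C)(C)O)CC[C@]21C | target

**Step count and risks**

Total step count: 14. Longest linear sequence: 14 steps (from 1; all other building blocks are purchased).

Steps most likely to fail:

Step 9 (key step). The coupling of the hindered, geminally substituted alkenylstannane may be slow, and ring closure at the fully substituted C10 terminus may be outrun by 1,7-hydrogen shifts of the triene or occur with poor facial selectivity.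

Step 2. The arene may be too weak a nucleophile toward the iminium ion, so that turnover is slow and an uncatalysed racemic pathway or double alkylation erodes the enantiomeric purity at C1'. The fallback is an auxiliary-controlled conjugate addition; it sets out from 3 and comes back at 5. Pinnick oxidation of 3 (NaClO2, NaH2PO4, 2-methylbut-2-ene) gives (E)-5-methylhex-2-enoic acid F1. Acylation of (R)-4-phenyloxazolidin-2-one through the pivaloyl mixed anhydride (PivCl, Et3N, LiCl) gives the N-enoyl oxazolidinone F2. 2,4,6-Trimethoxyphenylmagnesium bromide F3 (from 2-bromo-1,3,5-trimethoxybenzene and Mg) with CuBr·SMe2 should add to the chelated s-cis enoyl unit anti to the phenyl group and give the (3S)-adduct F4. LiBH4 removes the auxiliary to give the primary alcohol F5, and Dess–Martin oxidation gives 5.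

Step 6. The amine may fail to add to the fully substituted β-carbon next to the bulky C1 substituent, or the electron-rich ring may be iodinated instead. The fallback iodinates before the β-methyl group is present; it sets out from 8 and comes back at 13. Johnson iodination of 8 (I2, pyridine), which has an unhindered β-CH, gives the iodoenone F6. Sonogashira coupling with 12 (PdCl2(PPh3)2, CuI, i-Pr2NH) gives the alkynyl enone F7. Excess Me2CuLi followed by PhS(Cl)=N-t-Bu (conjugate methylation, then dehydrogenation of the enolate) should give 13.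

**Further compounds**

F1 | step 2 | (E)-5-methylhex-2-enoic acid | CC(C)C/C=C/C(=O)O
F2 | step 2 | (4R)-3-[(E)-5-methylhex-2-enoyl]-4-phenyloxazolidin-2-one | CC(C)C/C=C/C(=O)N1[C@H](c2ccccc2)COC1=O
F3 | step 2 | 2,4,6-trimethoxyphenylmagnesium bromide | COc1cc(OC)c([Mg]Br)c(OC)c1
F4 | step 2 | (4R)-3-[(3S)-5-methyl-3-(2,4,6-trimethoxyphenyl)hexanoyl]-4-phenyloxazolidin-2-one | CC(C)C[C@H](c1c(OC)cc(OC)cc1OC)CC(=O)N1[C@H](c2ccccc2)COC1=O
F5 | step 2 | (3S)-5-methyl-3-(2,4,6-trimethoxyphenyl)hexan-1-ol | CC(C)C[C@H](c1c(OC)cc(OC)cc1OC)CCO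
F6 | step 6 | (4S)-2-iodo-4-[(1S)-3-methyl-1-(2,4,6-trimethoxyphenyl)butyl]cyclohex-2-en-1-one | CC(C)C[C@H](c1c(OC)cc(OC)cc1OC)[C@@H]1CCC(=O)C(I)=C1
F7 | step 6 | (4R)-2-(3-hydroxy-3-methylbut-1-yn-1-yl)-4-[(1S)-3-methyl-1-(2,4,6-trimethoxyphenyl)butyl]cyclohex-2-en-1-one | CC(C)C[C@H](c1c(OC)cc(OC)cc1OC)[C@@H]1CCC(=O)C(C#CC(C)(C)O)=C1
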